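**Plan**

- Retrosynthetic cuts, in order: (a) the C8–CH2 bond to the lavandulyl group (Negishi coupling); (b) the C4–C4a aryl ketone bond of ring C (intramolecular Friedel–Crafts acylation); (c) the O1–C2 ether bond (Mitsunobu reaction).
- Forward: ring B with C2–C3–C4 (an allyl (R)-3-aryl-3-hydroxypropanoate) is hung on O1 of a 2-bromo-3,5-disilyloxyphenol (ring A), ring C is then closed by acylation, and the side chain is coupled last; rings A and B are bought as arenes.
- Enabling feature: in the seco-acid, C4a is the only unsubstituted carbon ortho to O1 (C8 holds bromine). It is a phloroglucinol carbon flanked by O1 and O5 and para to O7, and the tether O1–C2–C3 places the acyl carbon C4 over it for a six-membered closure.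
- Helpers: bromine at C8 (blocks, later replaced by the side chain), acetate on O4' (keeps the benzylic C2–O1 bond from ionising), silyl ethers on O5 and O7; all are replaced or removed in the last three steps.
- Stereochemistry: C2 (S) from asymmetric transfer hydrogenation to the (R)-carbinol followed by Mitsunobu inversion; the side-chain centre (R) from an Evans dienolate alkylation, carried through (S)-lavandulol and its iodide without touching the centre.

Key step: step 8

Remark: flavanone numbering (O1, C2, C3, C4, C4a, C5 to C8, C8a; ring B primed) is used for all intermediates; the six starting materials and all reagents are taken as purchasable.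

**Route**

Step 1
Reactants: 1 1-(4-hydroxy-2-methoxyphenyl)ethanone; 2 diallyl carbonate
Product: 3 allyl 3-(4-hydroxy-2-methoxyphenyl)-3-oxopropanoate
Conditions: NaH (3.5 equiv), THF, 65 °C; then aq. HCl
Reagents that add atoms: none
Why: Crossed Claisen condensation in which the ketone enolate (the phenoxide is a spectator) is C-acylated by the carbonate and the equilibrium is drawn to the product by deprotonation of the β-keto ester, the allyl ester being chosen because it can later be removed without acid or base.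

Step 2
Reactants: 3 allyl 3-(4-hydroxy-2-methoxyphenyl)-3-oxopropanoate
Product: 4 allyl 3-(4-acetoxy-2-methoxyphenyl)-3-oxopropanoate
Conditions: Ac2O (1.1 equiv), pyridine, CH2Cl2, 0 °C
Reagents that add atoms: acetic anhydride CC(=O)OC(C)=O
Why: O-acylation of the phenol, which under these conditions is far more nucleophilic than the keto ester; the electron-poor acetoxy group para to the future C2 is what later keeps that benzylic centre from ionising.

Step 3
Reactants: 4 allyl 3-(4-acetoxy-2-methoxyphenyl)-3-oxopropanoate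
Product: 5 allyl (3R)-3-(4-acetoxy-2-methoxyphenyl)-3-hydroxypropanoate
Conditions: RuCl[(R,R)-TsDPEN](p-cymene) (1 mol%), HCO2H/Et3N (5:2), DMF, 30 °C
Reagents that add atoms: none
Why: Noyori-type asymmetric transfer hydrogenation, in which the ruthenium hydride and the ligand N–H deliver hydride and proton to the aryl ketone through an outer-sphere six-membered transition state with the aryl group held by a CH–π contact to the cymene ring, so that the (R,R)-ligand should give the (R)-carbinol while the allyl alkene and both esters are left alone.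

Step 4
Reactants: 6 phloroglucinol
Product: 7 3,5-bis(tert-butyldimethylsilyloxy)phenol
Conditions: t-BuMe2SiCl (2.0 equiv), imidazole, DMF, 0 → 25 °C; separation from the mono- and tris-silyl ethers, which can be recycled
Reagents that add atoms: tert-butyldimethylsilyl chloride CC(C)(C)[Si](C)(C)Cl
Why: Imidazole-mediated O-silylation, which with the hard silicon electrophile occurs only at oxygen (no C-substitution of the phloroglucinol nucleus), so that the bis-silyl ether should be the main component of a statistical mixture.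

Step 5
Reactants: 7 3,5-bis(tert-butyldimethylsilyloxy)phenol
Product: 8 2-bromo-3,5-bis(tert-butyldimethylsilyloxy)phenol
Conditions: N-bromosuccinimide (1.0 equiv), diisopropylamine (10 mol%), CH2Cl2, −78 → −40 °C
Reagents that add atoms: N-bromosuccinimide O=C1CCC(=O)N1Br
Why: Amine-catalysed ortho-selective electrophilic bromination of a phenol, expected next to the hydrogen-bonded OH because the para position is shielded by two flanking silyloxy groups, with one equivalent at low temperature limiting dibromination.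

Step 6
Reactants: 8 2-bromo-3,5-bis(tert-butyldimethylsilyloxy)phenol; 5 allyl (3R)-3-(4-acetoxy-2-methoxyphenyl)-3-hydroxypropanoate
Product: 9 allyl (3S)-3-(4-acetoxy-2-methoxyphenyl)-3-[2-bromo-3,5-bis(tert-butyldimethylsilyloxy)phenoxy]propanoate
Conditions: PPh3, diisopropyl azodicarboxylate, toluene, −20 → 25 °C
Reagents that add atoms: none
Why: Mitsunobu etherification, an SN2 displacement of the alkoxyphosphonium ion by the acidic ortho-bromophenoxide that inverts the carbinol centre (R to S, the future C2), the acetoxy-substituted ring B and the non-polar solvent disfavouring the competing ionisation.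

Step 7
Reactants: 9 allyl (3S)-3-(4-acetoxy-2-methoxyphenyl)-3-[2-bromo-3,5-bis(tert-butyldimethylsilyloxy)phenoxy]propanoate
Product: 10 (3S)-3-(4-acetoxy-2-methoxyphenyl)-3-[2-bromo-3,5-bis(tert-butyldimethylsilyloxy)phenoxy]propanoic acid
Conditions: Pd(PPh3)4 (2 mol%), N-methylaniline (2 equiv), THF, 25 °C
Reagents that add atoms: none
Why: Tsuji–Trost deallylation, in which zerovalent palladium ionises the allyl ester to a π-allyl complex that is captured by the amine, a neutral unmasking that should spare the silyl ethers, the aryl acetate, the β-aryloxy stereocentre and, at this temperature with triphenylphosphine as ligand, the electron-rich aryl bromide.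

Step 8
Reactants: 10 (3S)-3-(4-acetoxy-2-methoxyphenyl)-3-[2-bromo-3,5-bis(tert-butyldimethylsilyloxy)phenoxy]propanoic acid
Product: 12 4-[(2S)-8-bromo-5,7-bis(tert-butyldimethylsilyloxy)-4-oxo-3,4-dihydro-2H-chromen-2-yl]-3-methoxyphenyl acetate, via mixed trifluoroacetic anhydride 11 (not isolated)
Conditions: (CF3CO)2O (1.5 equiv), CH2Cl2, −20 → 0 °C; aq. NaHCO3
Reagents that add atoms: none
Why: Intramolecular Friedel–Crafts acylation: the anhydride converts the acid into mixed anhydride 11, whose acyl carbon C4 (as such or as the acylium ion pair) is attacked by C4a of ring A to give an arenium ion that loses its proton, which sets free trifluoroacetic acid. The closest known reaction type is the cyclisation of 3-aryloxypropanoic and 3-aryl-3-aryloxypropanoic acids to chroman-4-ones and flavanones under anhydride or acid activation. Ring C closes in the 6-exo-trig mode, the acyl C=O lying outside the new ring. No stereocentre is formed, and C2 is carried through because none of its four bonds takes part. The step needs site selectivity and an intact C2–O1 bond: with bromine on C8, C4a is the only free position ortho to O1 and it is activated by O1 and O5 (ortho) and O7 (para), whereas the alternative five-membered closure onto ring B would have to occur meta to both of its oxygen substituents. Heterolysis of the benzylic C2–O1 bond is held back by the acetoxy group para to C2, the low temperature and the absence of a Lewis acid.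

Step 9
Reactants: 13 (4S)-4-benzyloxazolidin-2-one; 14 3-methylbut-2-enoyl chloride
Product: 16 (4S)-4-benzyl-3-(3-methylbut-2-enoyl)oxazolidin-2-one, via N-lithio oxazolidinone 15 (not isolated)
Conditions: n-BuLi, THF, −78 °C; then 14, −78 → 0 °C
Reagents that add atoms: none
Why: N-acylation of the lithiated oxazolidinone by the acid chloride (nucleophilic acyl substitution), run without an amine base so that no vinylketene is formed from the unsaturated acid chloride.

Step 10
Reactants: 16 (4S)-4-benzyl-3-(3-methylbut-2-enoyl)oxazolidin-2-one; 17 1-bromo-3-methylbut-2-ene (prenyl bromide)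
Product: 19 (4S)-4-benzyl-3-[(2S)-5-methyl-2-(prop-1-en-2-yl)hex-4-enoyl]oxazolidin-2-one, via sodium dienolate 18 (not isolated)
Conditions: NaN(SiMe3)2, THF, −78 °C; then 17, −78 → −40 °C
Reagents that add atoms: none
Why: Evans asymmetric alkylation in its deconjugative form, in which γ-deprotonation gives the chelated Z dienolate that is alkylated at the α-carbon on the face away from the benzyl group of the auxiliary, which sets the (S) centre and leaves the isopropenyl group.

Step 11
Reactants: 19 (4S)-4-benzyl-3-[(2S)-5-methyl-2-(prop-1-en-2-yl)hex-4-enoyl]oxazolidin-2-one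
Product: 20 (2S)-5-methyl-2-(prop-1-en-2-yl)hex-4-en-1-ol, (S)-lavandulol
Conditions: LiBH4, MeOH (1 equiv), Et2O, 0 °C
Reagents that add atoms: none
Why: Reductive cleavage of the N-acyl oxazolidinone by borohydride (hydride attack at the exocyclic, lithium-activated carbonyl), which releases the auxiliary and the primary alcohol without enolising the α-centre or touching the alkenes.

Step 12
Reactants: 20 (2S)-5-methyl-2-(prop-1-en-2-yl)hex-4-en-1-ol
Product: 21 (3S)-3-(iodomethyl)-2,6-dimethylhepta-1,5-diene, (S)-lavandulyl iodide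
Conditions: PPh3, I2, imidazole, CH2Cl2, 0 °C
Reagents that add atoms: iodine [I][I]
Why: Appel-type iodination, an SN2 displacement of the alkoxyphosphonium group by iodide at the primary carbon that does not involve the neighbouring stereocentre.

Step 13
Reactants: 12 4-[(2S)-8-bromo-5,7-bis(tert-butyldimethylsilyloxy)-4-oxo-3,4-dihydro-2H-chromen-2-yl]-3-methoxyphenyl acetate; 21 (3S)-3-(iodomethyl)-2,6-dimethylhepta-1,5-diene
Product: 23 4-{(2S)-5,7-bis(tert-butyldimethylsilyloxy)-8-[(2R)-5-methyl-2-(prop-1-en-2-yl)hex-4-en-1-yl]-4-oxo-3,4-dihydro-2H-chromen-2-yl}-3-methoxyphenyl acetate, via lavandulylzinc iodide 22 (not isolated)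
Conditions: 21, Zn dust (activated with BrCH2CH2Br and Me3SiCl), LiCl, THF, 40 °C; then 12, Pd(OAc)2 (5 mol%), SPhos (10 mol%), THF, 25 → 50 °C
Reagents that add atoms: none
Why: Negishi coupling, in which LiCl-assisted insertion of zinc into the primary C–I bond gives an alkylzinc iodide that transmetalates to the arylpalladium bromide formed at C8, and with the bulky biarylphosphine reductive elimination should outrun β-hydride elimination, so the side-chain centre (β to the metal, never bonded to it) is carried over unchanged (its descriptor becomes R only because CH2–aryl ranks below isopropenyl) while ketone, acetate, silyl ethers and C2 are inert to the non-basic reagent.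

Step 14
Reactants: 23 4-{(2S)-5,7-bis(tert-butyldimethylsilyloxy)-8-[(2R)-5-methyl-2-(prop-1-en-2-yl)hex-4-en-1-yl]-4-oxo-3,4-dihydro-2H-chromen-2-yl}-3-methoxyphenyl acetate
Product: 24 4-{(2S)-5,7-dihydroxy-8-[(2R)-5-methyl-2-(prop-1-en-2-yl)hex-4-en-1-yl]-4-oxo-3,4-dihydro-2H-chromen-2-yl}-3-methoxyphenyl acetate
Conditions: n-Bu4NF, AcOH (1:1, 3 equiv), THF, 0 °C
Reagents that add atoms: none
Why: Fluoride-induced cleavage of the two aryl silyl ethers, buffered with acetic acid so that no phenoxide accumulates and the flavanone cannot open by a retro-oxa-Michael reaction, the acetate on ring B being kept at this stage for the same reason.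

Step 15
Reactants: 24 4-{(2S)-5,7-dihydroxy-8-[(2R)-5-methyl-2-(prop-1-en-2-yl)hex-4-en-1-yl]-4-oxo-3,4-dihydro-2H-chromen-2-yl}-3-methoxyphenyl acetate
Product: 25 leachianone A
Conditions: NH4OAc (10 equiv), MeOH/H2O (4:1), 25 °C
Reagents that add atoms: none
Why: Ammonium acetate-mediated methanolysis (transesterification) of the aryl acetate at near-neutral pH, chosen because a ring B phenoxide would open ring C through a quinone methide and erase C2, and because the lavandulyl alkenes next to the free O7–H would not tolerate acid.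

**Compound list**

1 | 1-(4-hydroxy-2-methoxyphenyl)ethanone | CC(=O)c1ccc(O)cc1OC | starting material
2 | diallyl carbonate | C=CCOC(=O)OCC=C | starting material
3 | allyl 3-(4-hydroxy-2-methoxyphenyl)-3-oxopropanoate | C=CCOC(=O)CC(=O)c1ccc(O)cc1OC | intermediate
4 | allyl 3-(4-acetoxy-2-methoxyphenyl)-3-oxopropanoate | C=CCOC(=O)CC(=O)c1ccc(OC(C)=O)cc1OC | intermediate
5 | allyl (3R)-3-(4-acetoxy-2-methoxyphenyl)-3-hydroxypropanoate | C=CCOC(=O)C[C@@H](O)c1ccc(OC(C)=O)cc1OC | intermediate
6 | phloroglucinol (benzene-1,3,5-triol) | Oc1cc(O)cc(O)c1 | starting material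
7 | 3,5-bis(tert-butyldimethylsilyloxy)phenol | Oc1cc(O[Si](C)(C)C(C)(C)C)cc(O[Si](C)(C)C(C)(C)C)c1 | intermediate
8 | 2-bromo-3,5-bis(tert-butyldimethylsilyloxy)phenol | Oc1cc(O[Si](C)(C)C(C)(C)C)cc(O[Si](C)(C)C(C)(C)C)c1Br | intermediate
9 | allyl (3S)-3-(4-acetoxy-2-methoxyphenyl)-3-[2-bromo-3,5-bis(tert-butyldimethylsilyloxy)phenoxy]propanoate | C=CCOC(=O)C[C@H](Oc1cc(O[Si](C)(C)C(C)(C)C)cc(O[Si](C)(C)C(C)(C)C)c1Br)c1ccc(OC(C)=O)cc1OC | intermediate
10 | (3S)-3-(4-acetoxy-2-methoxyphenyl)-3-[2-bromo-3,5-bis(tert-butyldimethylsilyloxy)phenoxy]propanoic acid | OC(=O)C[C@H](Oc1cc(O[Si](C)(C)C(C)(C)C)cc(O[Si](C)(C)C(C)(C)C)c1Br)c1ccc(OC(C)=O)cc1OC | intermediate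
11 | mixed anhydride of acid 10 with trifluoroacetic acid (not isolated) | O=C(C[C@H](Oc1cc(O[Si](C)(C)C(C)(C)C)cc(O[Si](C)(C)C(C)(C)C)c1Br)c1ccc(OC(C)=O)cc1OC)OC(=O)C(F)(F)F | intermediate
12 | 4-[(2S)-8-bromo-5,7-bis(tert-butyldimethylsilyloxy)-4-oxo-3,4-dihydro-2H-chromen-2-yl]-3-methoxyphenyl acetate | Brc1c(O[Si](C)(C)C(C)(C)C)cc(O[Si](C)(C)C(C)(C)C)c2c1O[C@H](c1ccc(OC(C)=O)cc1OC)CC2=O | intermediate
13 | (4S)-4-benzyloxazolidin-2-one | O=C1N[C@@H](Cc2ccccc2)CO1 | starting material
14 | 3-methylbut-2-enoyl chloride | CC(C)=CC(=O)Cl | starting material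
15 | lithium salt of (4S)-4-benzyloxazolidin-2-one (not isolated) | O=C1[N-][C@@H](Cc2ccccc2)CO1.[Li+] | intermediate
16 | (4S)-4-benzyl-3-(3-methylbut-2-enoyl)oxazolidin-2-one | CC(C)=CC(=O)N1[C@@H](Cc2ccccc2)COC1=O | intermediate
17 | 1-bromo-3-methylbut-2-ene (prenyl bromide) | CC(C)=CCBr | starting material
18 | sodium (Z)-dienolate of imide 16 (not isolated) | C=C(C)/C=C(\[O-])N1[C@@H](Cc2ccccc2)COC1=O.[Na+] | intermediate
19 | (4S)-4-benzyl-3-[(2S)-5-methyl-2-(prop-1-en-2-yl)hex-4-enoyl]oxazolidin-2-one | C=C(C)[C@H](CC=C(C)C)C(=O)N1[C@@H](Cc2ccccc2)COC1=O | intermediate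
20 | (2S)-5-methyl-2-(prop-1-en-2-yl)hex-4-en-1-ol, (S)-lavandulol | C=C(C)[C@H](CC=C(C)C)CO | intermediate
21 | (3S)-3-(iodomethyl)-2,6-dimethylhepta-1,5-diene, (S)-lavandulyl iodide | C=C(C)[C@H](CC=C(C)C)CI | intermediate
22 | [(2S)-5-methyl-2-(prop-1-en-2-yl)hex-4-en-1-yl]zinc iodide (not isolated) | C=C(C)[C@H](CC=C(C)C)C[Zn]I | intermediate
23 | 4-{(2S)-5,7-bis(tert-butyldimethylsilyloxy)-8-[(2R)-5-methyl-2-(prop-1-en-2-yl)hex-4-en-1-yl]-4-oxo-3,4-dihydro-2H-chromen-2-yl}-3-methoxyphenyl acetate | C=C(C)[C@H](CC=C(C)C)Cc1c(O[Si](C)(C)C(C)(C)C)cc(O[Si](C)(C)C(C)(C)C)c2c1O[C@H](c1ccc(OC(C)=O)cc1OC)CC2=O | intermediate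
24 | 4-{(2S)-5,7-dihydroxy-8-[(2R)-5-methyl-2-(prop-1-en-2-yl)hex-4-en-1-yl]-4-oxo-3,4-dihydro-2H-chromen-2-yl}-3-methoxyphenyl acetate | C=C(C)[C@H](CC=C(C)C)Cc1c(O)cc(O)c2c1O[C@H](c1ccc(OC(C)=O)cc1OC)CC2=O | intermediate
25 | leachianone A, (2S)-5,7-dihydroxy-2-(4-hydroxy-2-methoxyphenyl)-8-[(2R)-5-methyl-2-(prop-1-en-2-yl)hex-4-en-1-yl]-2,3-dihydro-4H-chromen-4-one | C=C(C)[C@H](CC=C(C)C)Cc1c(O)cc(O)c2c1O[C@H](c1ccc(O)cc1OC)CC2=O | target

**Step count and risks**

Total: 15 steps. Longest linear sequence: 9 steps (steps 1, 2, 3, 6, 7, 8, 13, 14, 15).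

Risk 1, step 8 (ring closure). What may go wrong: acid-induced heterolysis of the benzylic C2–O1 bond running alongside the acylation, which would scramble C2 or sever ring A from the chain, and protodesilylation by the trifluoroacetic acid set free. The fallback sets out from acid 10 and comes back at 12. Acid 10 is condensed with dimethylamine hydrochloride (N-(3-dimethylaminopropyl)-N'-ethylcarbodiimide, N-methylmorpholine, CH2Cl2, 0 °C) to the N,N-dimethylamide F1. (CF3SO2)2O and 2-fluoropyridine (CH2Cl2, −78 → 0 °C) turn F1 into the O-triflyl iminium triflate F2, which closes onto C4a in a base-buffered intramolecular Vilsmeier–Haack acylation to the cyclic iminium triflate F3. Aqueous NaHCO3 then hydrolyses F3 to ketone 12. The electrophile is an iminium ion rather than an acyl trifluoroacetate, and the ring is closed in the presence of a pyridine base instead of free trifluoroacetic acid.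

Risk 2, step 13 (side-chain coupling). What may go wrong: slow oxidative addition of zerovalent palladium into the C8–Br bond, which is flanked by O1 and the silyloxy group on C7, so that β-hydride elimination of the alkylpalladium and protodemetalation of the zinc reagent take over. The fallback sets out from bromophenol 8 and iodide 21 and comes back at 23; it puts the side chain in before the ether and the ring. Zinc reagent 22 (from 21) is coupled with the free phenol 8 (Pd(OAc)2, SPhos, THF, 50–65 °C, slow addition of 22), where neither a ketone nor C2 limits temperature or excess, to give the 2-lavandulylphenol F4. Mitsunobu reaction of F4 with carbinol 5 gives the aryl ether allyl ester F5, and Tsuji–Trost deallylation gives the acid F6. (CF3CO)2O (CH2Cl2, −20 → 0 °C) converts F6 through its mixed trifluoroacetic anhydride F7 into 23, C8 now being blocked by the side chain itself.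

Risk 3, step 6 (ether formation). What may go wrong: elimination of the alkoxyphosphonium intermediate to the cinnamate, and partial ionisation with erosion of configuration, when attack by the ortho-bromophenoxide is too slow. The fallback sets out from phenol 7 and carbinol 5 and comes back at 12; it uses the unhindered phenol and brominates last. Mitsunobu reaction of 7 with 5 gives the bromine-free aryl ether allyl ester F8, and deallylation gives the acid F9. Ring closure with (CF3CO)2O through the mixed trifluoroacetic anhydride F10 (either ortho position, the ring being symmetric) gives the 5,7-disilyloxyflavanone F11. N-Bromosuccinimide (CH2Cl2, −78 °C) should brominate F11 at C8, C6 being shielded by two flanking silyloxy groups, which returns 12.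

**Further compounds**

F1 | step 8 | N,N-dimethylamide of acid 10, (3S)-3-(4-acetoxy-2-methoxyphenyl)-3-[2-bromo-3,5-bis(tert-butyldimethylsilyloxy)phenoxy]-N,N-dimethylpropanamide | CN(C)C(=O)C[C@H](Oc1cc(O[Si](C)(C)C(C)(C)C)cc(O[Si](C)(C)C(C)(C)C)c1Br)c1ccc(OC(C)=O)cc1OC
F2 | step 8 | O-triflyl iminium triflate of amide F1 | C[N+](C)=C(OS(=O)(=O)C(F)(F)F)C[C@H](Oc1cc(O[Si](C)(C)C(C)(C)C)cc(O[Si](C)(C)C(C)(C)C)c1Br)c1ccc(OC(C)=O)cc1OC.[O-]S(=O)(=O)C(F)(F)F
F3 | step 8 | cyclic iminium triflate, N-[(2S)-2-(4-acetoxy-2-methoxyphenyl)-8-bromo-5,7-bis(tert-butyldimethylsilyloxy)-2,3-dihydro-4H-chromen-4-ylidene]-N-methylmethanaminium trifluoromethanesulfonate | Brc1c(O[Si](C)(C)C(C)(C)C)cc(O[Si](C)(C)C(C)(C)C)c2c1O[C@H](c1ccc(OC(C)=O)cc1OC)CC2=[N+](C)C.[O-]S(=O)(=O)C(F)(F)F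
F4 | step 13 | 2-lavandulylphenol, 3,5-bis(tert-butyldimethylsilyloxy)-2-[(2R)-5-methyl-2-(prop-1-en-2-yl)hex-4-en-1-yl]phenol | C=C(C)[C@H](CC=C(C)C)Cc1c(O)cc(O[Si](C)(C)C(C)(C)C)cc1O[Si](C)(C)C(C)(C)C
F5 | step 13 | aryl ether allyl ester, allyl (3S)-3-(4-acetoxy-2-methoxyphenyl)-3-{3,5-bis(tert-butyldimethylsilyloxy)-2-[(2R)-5-methyl-2-(prop-1-en-2-yl)hex-4-en-1-yl]phenoxy}propanoate | C=CCOC(=O)C[C@H](Oc1cc(O[Si](C)(C)C(C)(C)C)cc(O[Si](C)(C)C(C)(C)C)c1C[C@@H](CC=C(C)C)C(C)=C)c1ccc(OC(C)=O)cc1OC
F6 | step 13 | acid, (3S)-3-(4-acetoxy-2-methoxyphenyl)-3-{3,5-bis(tert-butyldimethylsilyloxy)-2-[(2R)-5-methyl-2-(prop-1-en-2-yl)hex-4-en-1-yl]phenoxy}propanoic acid | OC(=O)C[C@H](Oc1cc(O[Si](C)(C)C(C)(C)C)cc(O[Si](C)(C)C(C)(C)C)c1C[C@@H](CC=C(C)C)C(C)=C)c1ccc(OC(C)=O)cc1OC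
F7 | step 13 | mixed trifluoroacetic anhydride of acid F6 | O=C(C[C@H](Oc1cc(O[Si](C)(C)C(C)(C)C)cc(O[Si](C)(C)C(C)(C)C)c1C[C@@H](CC=C(C)C)C(C)=C)c1ccc(OC(C)=O)cc1OC)OC(=O)C(F)(F)F
F8 | step 6 | bromine-free aryl ether allyl ester, allyl (3S)-3-(4-acetoxy-2-methoxyphenyl)-3-[3,5-bis(tert-butyldimethylsilyloxy)phenoxy]propanoate | C=CCOC(=O)C[C@H](Oc1cc(O[Si](C)(C)C(C)(C)C)cc(O[Si](C)(C)C(C)(C)C)c1)c1ccc(OC(C)=O)cc1OC
F9 | step 6 | acid, (3S)-3-(4-acetoxy-2-methoxyphenyl)-3-[3,5-bis(tert-butyldimethylsilyloxy)phenoxy]propanoic acid | OC(=O)C[C@H](Oc1cc(O[Si](C)(C)C(C)(C)C)cc(O[Si](C)(C)C(C)(C)C)c1)c1ccc(OC(C)=O)cc1OC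
F10 | step 6 | mixed trifluoroacetic anhydride of acid F9 | O=C(C[C@H](Oc1cc(O[Si](C)(C)C(C)(C)C)cc(O[Si](C)(C)C(C)(C)C)c1)c1ccc(OC(C)=O)cc1OC)OC(=O)C(F)(F)F
F11 | step 6 | 5,7-disilyloxyflavanone, 4-[(2S)-5,7-bis(tert-butyldimethylsilyloxy)-4-oxo-3,4-dihydro-2H-chromen-2-yl]-3-methoxyphenyl acetate | CC(C)(C)[Si](C)(C)Oc1cc(O[Si](C)(C)C(C)(C)C)c2c(c1)O[C@H](c1ccc(OC(C)=O)cc1OC)CC2=O
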